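**Plan**

- Numbering: C10 is the OCH2 carbon on C1. Ring A is C1–C2–C3–C4=C5–C9 and ring B is C5–C6–C7–C8–C9. C7 carries the lactone carbonyl C11, C8 the lactone oxygen, and C4 the quaternary carbon C1' of ring D.
- The enabling feature is the tetrasubstituted C4=C5 bond shared by rings A and B, with C3 cis to C9 and the vicinal sp3 pair C9–C1 beside it. This is the imprint of a syn addition of two carbons across an alkyne C4≡C5 tethered to a former alkene C9=C1, so C5–C9, C1–C2 and C3–C4 are cut together ([2+2+2] of a 1,6-enyne with ethylene).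
- Before that cut, the β-lactone is opened at C11–O and C10 is taken back to an ester carbon, because an acyloxymethyl group on the rhodium-bound C1 would invite β-oxygen and β-hydride elimination. The enyne is then cut at C7–C8 (aldol) and C5–C6 (acetylide/oxetane).
- Forward: ring D with its quaternary centre is built first, the C5–C6–C7–C11 chain is attached, the aldol adds C8–C9–C1–C10, rings B and A close in one step, and the β-lactone ring closes last.
- Stereochemistry: C1' comes from a reagent-controlled cyclopropanation followed by hydrogenolysis; C7 and C8 from an auxiliary-controlled syn-aldol; C9 from C8 by substrate control in the cycloaddition; C1 from the E geometry of the enoate.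

Key step: step 15

Remark: the facial sense of the cyclopropanation in step 4 is assigned from the established model for this dioxaborolane (the (4R,5R) reagent is taken to give (1R,6S)-6), and (R)-BINAP in step 15 stands for whichever ligand antipode proves matched with the substrate bias.

**Route**

Step 1
Reactants: 1 3,3-dimethylcyclohexanone
Product: 3 5,5-dimethylcyclohex-1-en-1-yl trifluoromethanesulfonate, via kinetic lithium enolate 2 (not isolated)
Conditions: LiN(i-Pr)2, THF, −78 °C; then PhNTf2, −78 → 0 °C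
Reagents that add atoms: N-phenylbis(trifluoromethanesulfonimide), O=S(=O)(N(c1ccccc1)S(=O)(=O)C(F)(F)F)C(F)(F)F
Why: Kinetic deprotonation by the hindered amide base should occur at C6, away from the neopentyl C2 methylene, and O-sulfonylation of the enolate (enol triflate formation) fixes the double bond on that side.

Step 2
Reactants: 3 5,5-dimethylcyclohex-1-en-1-yl trifluoromethanesulfonate
Product: 4 methyl 5,5-dimethylcyclohex-1-ene-1-carboxylate
Conditions: Pd(OAc)2 (cat.), PPh3, CO (1 atm), Et3N, MeOH/DMF, 60 °C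
Reagents that add atoms: carbon monoxide, [C-]#[O+]; methanol, CO
Why: Palladium-catalysed alkoxycarbonylation of an enol triflate (oxidative addition to zerovalent palladium, CO insertion, methanolysis) is a standard entry to cyclohexenecarboxylates.

Step 3
Reactants: 4 methyl 5,5-dimethylcyclohex-1-ene-1-carboxylate
Product: 5 (5,5-dimethylcyclohex-1-en-1-yl)methanol
Conditions: i-Bu2AlH (2.5 equiv), CH2Cl2, −78 → 0 °C; aq. potassium sodium tartrate
Reagents that add atoms: none
Why: 1,2-Reduction of the conjugated ester by the aluminium hydride should give the allylic alcohol without touching the trisubstituted alkene.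

Step 4
Reactants: 5 (5,5-dimethylcyclohex-1-en-1-yl)methanol
Product: 6 [(1R,6S)-3,3-dimethylbicyclo[4.1.0]heptan-1-yl]methanol
Conditions: Et2Zn, CH2I2, DME, CH2Cl2, −10 °C; (4R,5R)-2-butyl-N,N,N',N'-tetramethyl-1,3,2-dioxaborolane-4,5-dicarboxamide (1.2 equiv), then 5, −10 °C → rt
Reagents that add atoms: diiodomethane, ICI
Why: In this Charette asymmetric cyclopropanation the allylic zinc alkoxide bound to the chiral dioxaborolane directs the Simmons–Smith methylene transfer to one alkene face, which sets C1 (R) and C6 (S) of the bicycle and thereby the later quaternary centre.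

Step 5
Reactants: 6 [(1R,6S)-3,3-dimethylbicyclo[4.1.0]heptan-1-yl]methanol
Product: 7 [(1S)-1,3,3-trimethylcyclohexyl]methanol
Conditions: H2 (3 atm), PtO2 (cat.), AcOH, rt
Reagents that add atoms: none
Why: Catalytic hydrogenolysis of the cyclopropane over platinum should cleave the least substituted C6–C7 bond, turning the cyclopropane methylene into the methyl group of the quaternary centre without touching its configuration.

Step 6
Reactants: 7 [(1S)-1,3,3-trimethylcyclohexyl]methanol
Product: 8 (1S)-1,3,3-trimethylcyclohexane-1-carbaldehyde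
Conditions: Dess–Martin periodinane, CH2Cl2, rt
Reagents that add atoms: none
Why: Dess–Martin oxidation of the neopentyl primary alcohol should give an aldehyde that has no α-hydrogen and therefore cannot epimerise.

Step 7
Reactants: 8 (1S)-1,3,3-trimethylcyclohexane-1-carbaldehyde
Product: 9 (1S)-1-ethynyl-1,3,3-trimethylcyclohexane
Conditions: dimethyl (1-diazo-2-oxopropyl)phosphonate, K2CO3, MeOH, 0 °C → rt
Reagents that add atoms: dimethyl (1-diazo-2-oxopropyl)phosphonate, CC(=O)C(=[N+]=[N-])P(=O)(OC)OC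
Why: The Ohira–Bestmann (Seyferth–Gilbert) homologation converts the non-enolisable aldehyde into the terminal alkyne through a 1,2-shift in the alkylidene carbene.

Step 8
Reactants: 9 (1S)-1-ethynyl-1,3,3-trimethylcyclohexane; 10 oxetane
Product: 12 5-[(1S)-1,3,3-trimethylcyclohexyl]pent-4-yn-1-ol, via lithium acetylide 11 (not isolated)
Conditions: n-BuLi, THF, −78 °C; BF3·OEt2, then 10, −78 °C
Reagents that add atoms: none
Why: The lithium acetylide opens the BF3-activated oxetane in an SN2 ring opening, which adds C6, C7 and C11 in one operation.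

Step 9
Reactants: 12 5-[(1S)-1,3,3-trimethylcyclohexyl]pent-4-yn-1-ol
Product: 13 5-[(1S)-1,3,3-trimethylcyclohexyl]pent-4-ynoic acid
Conditions: TEMPO (cat.), PhI(OAc)2 (2.2 equiv), MeCN/H2O (1:1), rt
Reagents that add atoms: water, O
Why: The TEMPO-catalysed oxidation with PhI(OAc)2 in aqueous acetonitrile is a mild direct alcohol-to-acid oxidation that leaves the alkyne untouched.

Step 10
Reactants: 13 5-[(1S)-1,3,3-trimethylcyclohexyl]pent-4-ynoic acid; 14 (4R)-4-benzyl-1,3-oxazolidin-2-one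
Product: 16 (4R)-4-benzyl-3-{5-[(1S)-1,3,3-trimethylcyclohexyl]pent-4-ynoyl}-1,3-oxazolidin-2-one, via mixed pivalic anhydride 15 (not isolated)
Conditions: t-BuCOCl, Et3N, THF, −20 °C; then 14, LiCl, −20 °C → rt
Reagents that add atoms: none
Why: N-Acylation of the oxazolidinone through the mixed pivalic anhydride with LiCl/Et3N activation is the standard way to attach this auxiliary to an acid without strong base.

Step 11
Reactants: 16 (4R)-4-benzyl-3-{5-[(1S)-1,3,3-trimethylcyclohexyl]pent-4-ynoyl}-1,3-oxazolidin-2-one; 17 ethyl (2E)-4-oxobut-2-enoate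
Product: 19 ethyl (2E,4S,5R)-5-{[(4R)-4-benzyl-2-oxo-1,3-oxazolidin-3-yl]carbonyl}-4-hydroxy-8-[(1S)-1,3,3-trimethylcyclohexyl]oct-2-en-7-ynoate, via Z-dibutylboron enolate 18 (not isolated)
Conditions: n-Bu2BOTf, i-Pr2NEt, CH2Cl2, 0 °C; then 17, −78 → 0 °C; pH 7 buffer, MeOH, H2O2
Reagents that add atoms: none
Why: In this Evans syn-aldol reaction the Z-boron enolate adds to the aldehyde carbon through a chair Zimmerman–Traxler transition state on the face opposite the benzyl group of the (R)-auxiliary, which sets C7 (R) and C8 (S) in the syn relationship.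

Step 12
Reactants: 19 ethyl (2E,4S,5R)-5-{[(4R)-4-benzyl-2-oxo-1,3-oxazolidin-3-yl]carbonyl}-4-hydroxy-8-[(1S)-1,3,3-trimethylcyclohexyl]oct-2-en-7-ynoate
Product: 20 ethyl (2E,4S,5R)-5-{[(4R)-4-benzyl-2-oxo-1,3-oxazolidin-3-yl]carbonyl}-4-[(tert-butyldimethylsilyl)oxy]-8-[(1S)-1,3,3-trimethylcyclohexyl]oct-2-en-7-ynoate
Conditions: TBSOTf, 2,6-lutidine, CH2Cl2, −78 → 0 °C
Reagents that add atoms: tert-butyldimethylsilyl trifluoromethanesulfonate, CC(C)(C)[Si](C)(C)OS(=O)(=O)C(F)(F)F
Why: Silylation of the secondary aldol hydroxyl with the silyl triflate and a hindered pyridine base is fast at low temperature and avoids retro-aldol cleavage.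

Step 13
Reactants: 20 ethyl (2E,4S,5R)-5-{[(4R)-4-benzyl-2-oxo-1,3-oxazolidin-3-yl]carbonyl}-4-[(tert-butyldimethylsilyl)oxy]-8-[(1S)-1,3,3-trimethylcyclohexyl]oct-2-en-7-ynoate
Product: 22 (2R,3S,4E)-3-[(tert-butyldimethylsilyl)oxy]-6-ethoxy-6-oxo-2-{3-[(1S)-1,3,3-trimethylcyclohexyl]prop-2-yn-1-yl}hex-4-enoic acid, via peroxy acid 21 (not isolated)
Conditions: LiOH, H2O2, THF/H2O (3:1), 0 °C; aq. Na2SO3; HCl to pH 3
Reagents that add atoms: hydrogen peroxide, OO
Why: In this auxiliary hydrolysis the hydroperoxide anion attacks the exocyclic imide carbonyl selectively, the peroxy acid is reduced by sulfite, and at 0 °C the ethyl enoate, the silyl ether and the α-stereocentre should remain intact.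

Step 14
Reactants: 22 (2R,3S,4E)-3-[(tert-butyldimethylsilyl)oxy]-6-ethoxy-6-oxo-2-{3-[(1S)-1,3,3-trimethylcyclohexyl]prop-2-yn-1-yl}hex-4-enoic acid
Product: 23 6-tert-butyl 1-ethyl (2E,4S,5R)-4-[(tert-butyldimethylsilyl)oxy]-5-{3-[(1S)-1,3,3-trimethylcyclohexyl]prop-2-yn-1-yl}hex-2-enedioate
Conditions: O-tert-butyl-N,N'-diisopropylisourea, CH2Cl2, rt → 40 °C
Reagents that add atoms: O-tert-butyl-N,N'-diisopropylisourea, CC(C)N=C(OC(C)(C)C)NC(C)C
Why: tert-Butyl transfer from the isourea to the carboxylic acid (isourea esterification) proceeds under neutral conditions, so the hindered acid is esterified without epimerisation or loss of the silyl ether.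

Step 15
Reactants: 23 6-tert-butyl 1-ethyl (2E,4S,5R)-4-[(tert-butyldimethylsilyl)oxy]-5-{3-[(1S)-1,3,3-trimethylcyclohexyl]prop-2-yn-1-yl}hex-2-enedioate; 24 ethylene
Product: 25 2-tert-butyl 7-ethyl (1S,2R,7S,7aR)-1-[(tert-butyldimethylsilyl)oxy]-4-[(1S)-1,3,3-trimethylcyclohexyl]-2,3,5,6,7,7a-hexahydro-1H-indene-2,7-dicarboxylate
Conditions: [Rh(cod)2]BF4 (10 mol%), (R)-BINAP (10 mol%), 24 (5 atm), ClCH2CH2Cl, 60 °C
Reagents that add atoms: none
Why: Proposed new method: oxidative cyclisation of the alkyne and the E-enoate on the cationic monovalent rhodium–BINAP fragment should give a trivalent rhodacyclopentene in which C5–C9 is formed and five-membered ring B is closed in the exo mode, with rhodium bound to C4 and to the ester-bearing C1, which has no exocyclic β-hydrogen and no β-leaving group; ethylene then inserts (C1–C2) and C(sp3)–C(sp2) reductive elimination from the rhodacycloheptene forms C3–C4, closing six-membered ring A and leaving the alkyne carbons as the C4=C5 bond. The closest known reaction type is the rhodium–BINAP-catalysed [2+2+2] cycloaddition of 1,6-enynes with acrylamides or with alkynes; what is new is ethylene as an unactivated two-carbon partner combined with a tert-alkyl-substituted alkyne. C9 is controlled by the allylic C8 silyloxy stereocentre, whose C–H bond eclipses the alkene (minimal A(1,3) strain) so that C5 and the metal add to the face anti to the silyloxy group. C1 follows from C9 because both new bonds to the alkene form on the same face, so the E geometry becomes the trans arrangement of C8 and C10 on ring A. The step needs reductive elimination to outrun β-hydride loss from the seven-membered rhodacycle and needs ethylene to be taken up in preference to a second enyne, which the chelating bisphosphine, the ethylene pressure and dilution are meant to secure.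

Step 16
Reactants: 25 2-tert-butyl 7-ethyl (1S,2R,7S,7aR)-1-[(tert-butyldimethylsilyl)oxy]-4-[(1S)-1,3,3-trimethylcyclohexyl]-2,3,5,6,7,7a-hexahydro-1H-indene-2,7-dicarboxylate
Product: 26 tert-butyl (1S,2R,7S,7aR)-1-[(tert-butyldimethylsilyl)oxy]-7-(hydroxymethyl)-4-[(1S)-1,3,3-trimethylcyclohexyl]-2,3,5,6,7,7a-hexahydro-1H-indene-2-carboxylate
Conditions: LiBH4, MeOH (1 equiv), THF, 0 °C → rt
Reagents that add atoms: none
Why: This chemoselective ester reduction relies on LiBH4 reducing the ethyl ester much faster than the α-branched tert-butyl ester, and no stereocentre is touched.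

Step 17
Reactants: 26 tert-butyl (1S,2R,7S,7aR)-1-[(tert-butyldimethylsilyl)oxy]-7-(hydroxymethyl)-4-[(1S)-1,3,3-trimethylcyclohexyl]-2,3,5,6,7,7a-hexahydro-1H-indene-2-carboxylate
Product: 27 tert-butyl (1S,2R,7S,7aR)-7-[(butanoyloxy)methyl]-1-[(tert-butyldimethylsilyl)oxy]-4-[(1S)-1,3,3-trimethylcyclohexyl]-2,3,5,6,7,7a-hexahydro-1H-indene-2-carboxylate
Conditions: (n-PrCO)2O, Et3N, DMAP (cat.), CH2Cl2, 0 °C → rt
Reagents that add atoms: butanoic anhydride, CCCC(=O)OC(=O)CCC
Why: DMAP-catalysed acylation of the primary alcohol with the anhydride installs the butanoate under conditions that leave the silyl ether and the tert-butyl ester intact.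

Step 18
Reactants: 27 tert-butyl (1S,2R,7S,7aR)-7-[(butanoyloxy)methyl]-1-[(tert-butyldimethylsilyl)oxy]-4-[(1S)-1,3,3-trimethylcyclohexyl]-2,3,5,6,7,7a-hexahydro-1H-indene-2-carboxylate
Product: 28 (1S,2R,7S,7aR)-7-[(butanoyloxy)methyl]-1-hydroxy-4-[(1S)-1,3,3-trimethylcyclohexyl]-2,3,5,6,7,7a-hexahydro-1H-indene-2-carboxylic acid
Conditions: CF3CO2H/CH2Cl2/H2O (10:10:1), 0 °C → rt
Reagents that add atoms: none
Why: Acidolysis should cleave the tert-butyl ester by alkyl–oxygen fission and the silyl ether by protodesilylation in one operation, while the primary butanoate is stable to aqueous CF3CO2H at this temperature.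

Step 19
Reactants: 28 (1S,2R,7S,7aR)-7-[(butanoyloxy)methyl]-1-hydroxy-4-[(1S)-1,3,3-trimethylcyclohexyl]-2,3,5,6,7,7a-hexahydro-1H-indene-2-carboxylic acid
Product: 29 target
Conditions: BOPCl, Et3N, CH2Cl2 (0.02 M), rt
Reagents that add atoms: none
Why: Carboxyl activation of the cis β-hydroxy acid followed by 4-exo-trig attack of the C8 hydroxyl (β-lactonisation with retention at C8) should close the lactone that the cis-disposed groups on ring B can span.

**Compound list**

1 | 3,3-dimethylcyclohexanone | CC1(C)CCCC(=O)C1 | starting material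
2 | lithium 5,5-dimethylcyclohex-1-en-1-olate (not isolated) | [Li]OC1=CCCC(C)(C)C1 | intermediate
3 | 5,5-dimethylcyclohex-1-en-1-yl trifluoromethanesulfonate | CC1(C)CCC=C(OS(=O)(=O)C(F)(F)F)C1 | intermediate
4 | methyl 5,5-dimethylcyclohex-1-ene-1-carboxylate | COC(=O)C1=CCCC(C)(C)C1 | intermediate
5 | (5,5-dimethylcyclohex-1-en-1-yl)methanol | OCC1=CCCC(C)(C)C1 | intermediate
6 | [(1R,6S)-3,3-dimethylbicyclo[4.1.0]heptan-1-yl]methanol | OC[C@@]12C[C@@H]1CCC(C)(C)C2 | intermediate
7 | [(1S)-1,3,3-trimethylcyclohexyl]methanol | OC[C@@]1(C)CCCC(C)(C)C1 | intermediate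
8 | (1S)-1,3,3-trimethylcyclohexane-1-carbaldehyde | O=C[C@@]1(C)CCCC(C)(C)C1 | intermediate
9 | (1S)-1-ethynyl-1,3,3-trimethylcyclohexane | C#C[C@@]1(C)CCCC(C)(C)C1 | intermediate
10 | oxetane | C1COC1 | starting material
11 | lithium acetylide of 9 (not isolated) | [Li]C#C[C@@]1(C)CCCC(C)(C)C1 | intermediate
12 | 5-[(1S)-1,3,3-trimethylcyclohexyl]pent-4-yn-1-ol | OCCCC#C[C@@]1(C)CCCC(C)(C)C1 | intermediate
13 | 5-[(1S)-1,3,3-trimethylcyclohexyl]pent-4-ynoic acid | OC(=O)CCC#C[C@@]1(C)CCCC(C)(C)C1 | intermediate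
14 | (4R)-4-benzyl-1,3-oxazolidin-2-one | O=C1N[C@H](Cc2ccccc2)CO1 | starting material
15 | 2,2-dimethylpropanoic 5-[(1S)-1,3,3-trimethylcyclohexyl]pent-4-ynoic anhydride (not isolated) | CC(C)(C)C(=O)OC(=O)CCC#C[C@@]1(C)CCCC(C)(C)C1 | intermediate
16 | (4R)-4-benzyl-3-{5-[(1S)-1,3,3-trimethylcyclohexyl]pent-4-ynoyl}-1,3-oxazolidin-2-one | O=C(CCC#C[C@@]1(C)CCCC(C)(C)C1)N1[C@H](Cc2ccccc2)COC1=O | intermediate
17 | ethyl (2E)-4-oxobut-2-enoate | CCOC(=O)/C=C/C=O | starting material
18 | (4R)-4-benzyl-3-{(1Z)-1-[(dibutylboranyl)oxy]-5-[(1S)-1,3,3-trimethylcyclohexyl]pent-1-en-4-yn-1-yl}-1,3-oxazolidin-2-one (not isolated) | CCCCB(CCCC)O/C(=C\CC#C[C@@]1(C)CCCC(C)(C)C1)N1[C@H](Cc2ccccc2)COC1=O | intermediate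
19 | ethyl (2E,4S,5R)-5-{[(4R)-4-benzyl-2-oxo-1,3-oxazolidin-3-yl]carbonyl}-4-hydroxy-8-[(1S)-1,3,3-trimethylcyclohexyl]oct-2-en-7-ynoate | CCOC(=O)/C=C/[C@H](O)[C@@H](CC#C[C@@]1(C)CCCC(C)(C)C1)C(=O)N1[C@H](Cc2ccccc2)COC1=O | intermediate
20 | ethyl (2E,4S,5R)-5-{[(4R)-4-benzyl-2-oxo-1,3-oxazolidin-3-yl]carbonyl}-4-[(tert-butyldimethylsilyl)oxy]-8-[(1S)-1,3,3-trimethylcyclohexyl]oct-2-en-7-ynoate | CCOC(=O)/C=C/[C@H](O[Si](C)(C)C(C)(C)C)[C@@H](CC#C[C@@]1(C)CCCC(C)(C)C1)C(=O)N1[C@H](Cc2ccccc2)COC1=O | intermediate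
21 | (2R,3S,4E)-3-[(tert-butyldimethylsilyl)oxy]-6-ethoxy-6-oxo-2-{3-[(1S)-1,3,3-trimethylcyclohexyl]prop-2-yn-1-yl}hex-4-eneperoxoic acid (not isolated) | CCOC(=O)/C=C/[C@H](O[Si](C)(C)C(C)(C)C)[C@@H](CC#C[C@@]1(C)CCCC(C)(C)C1)C(=O)OO | intermediate
22 | (2R,3S,4E)-3-[(tert-butyldimethylsilyl)oxy]-6-ethoxy-6-oxo-2-{3-[(1S)-1,3,3-trimethylcyclohexyl]prop-2-yn-1-yl}hex-4-enoic acid | CCOC(=O)/C=C/[C@H](O[Si](C)(C)C(C)(C)C)[C@@H](CC#C[C@@]1(C)CCCC(C)(C)C1)C(=O)O | intermediate
23 | 6-tert-butyl 1-ethyl (2E,4S,5R)-4-[(tert-butyldimethylsilyl)oxy]-5-{3-[(1S)-1,3,3-trimethylcyclohexyl]prop-2-yn-1-yl}hex-2-enedioate | CCOC(=O)/C=C/[C@H](O[Si](C)(C)C(C)(C)C)[C@@H](CC#C[C@@]1(C)CCCC(C)(C)C1)C(=O)OC(C)(C)C | intermediate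
24 | ethylene | C=C | starting material
25 | 2-tert-butyl 7-ethyl (1S,2R,7S,7aR)-1-[(tert-butyldimethylsilyl)oxy]-4-[(1S)-1,3,3-trimethylcyclohexyl]-2,3,5,6,7,7a-hexahydro-1H-indene-2,7-dicarboxylate | CCOC(=O)[C@H]1CCC([C@@]2(C)CCCC(C)(C)C2)=C2C[C@@H](C(=O)OC(C)(C)C)[C@@H](O[Si](C)(C)C(C)(C)C)[C@@H]21 | intermediate
26 | tert-butyl (1S,2R,7S,7aR)-1-[(tert-butyldimethylsilyl)oxy]-7-(hydroxymethyl)-4-[(1S)-1,3,3-trimethylcyclohexyl]-2,3,5,6,7,7a-hexahydro-1H-indene-2-carboxylate | OC[C@H]1CCC([C@@]2(C)CCCC(C)(C)C2)=C2C[C@@H](C(=O)OC(C)(C)C)[C@@H](O[Si](C)(C)C(C)(C)C)[C@@H]21 | intermediate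
27 | tert-butyl (1S,2R,7S,7aR)-7-[(butanoyloxy)methyl]-1-[(tert-butyldimethylsilyl)oxy]-4-[(1S)-1,3,3-trimethylcyclohexyl]-2,3,5,6,7,7a-hexahydro-1H-indene-2-carboxylate | CCCC(=O)OC[C@H]1CCC([C@@]2(C)CCCC(C)(C)C2)=C2C[C@@H](C(=O)OC(C)(C)C)[C@@H](O[Si](C)(C)C(C)(C)C)[C@@H]21 | intermediate
28 | (1S,2R,7S,7aR)-7-[(butanoyloxy)methyl]-1-hydroxy-4-[(1S)-1,3,3-trimethylcyclohexyl]-2,3,5,6,7,7a-hexahydro-1H-indene-2-carboxylic acid | CCCC(=O)OC[C@H]1CCC([C@@]2(C)CCCC(C)(C)C2)=C2C[C@@H](C(=O)O)[C@@H](O)[C@@H]21 | intermediate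
29 | target (C1 S, C7 R, C8 S, C9 R, C1' S in the numbering of the plan) | CCCC(=O)OC[C@H]1CCC([C@@]2(C)CCCC(C)(C)C2)=C2C[C@H]3C(=O)O[C@H]3[C@@H]21 | target

**Step count**

Total: 19 steps. Longest linear sequence: 19 steps (1 → 29).

**Steps most likely to fail**

Step 15. The seven-membered rhodacycle may lose a β-hydrogen faster than it closes ring A, ethylene may fail to insert next to the bulky C1' group, or the facial bias of C8 may be too small. The fallback sets out from 23 and comes back at 25, and it changes the two-carbon partner to one whose chemistry is established. Under the same [Rh(cod)2]BF4/BINAP system and acetylene (1 atm), 23 would enter the known enyne–alkyne [2+2+2] cycloaddition. There ring A closes by C(sp2)–C(sp2) reductive elimination from a rhodacycloheptadiene with no sp3 carbon in the two-carbon unit, which gives the cyclohexa-1,3-diene diester F1 (25 with an additional C2=C3 double bond). Diimide (2-nitrobenzenesulfonyl hydrazide, Et3N, CH2Cl2, rt) would then saturate the disubstituted C2=C3 bond and leave the tetrasubstituted C4=C5 bond, which gives 25.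

Step 13. Exocyclic cleavage of the hindered α-branched silyloxy imide may be slow, so that saponification of the ethyl ester, conjugate attack of hydroperoxide on the enoate or endocyclic opening of the auxiliary compete. The fallback sets out from 19 and comes back at 23 by changing the order of operations. The unprotected aldol adduct 19, whose imide is much less shielded, is cleaved with LiOH/H2O2 at 0 °C; sulfite reduction of the hydroxy peroxy acid F2 gives the β-hydroxy acid F3. tert-Butyl transfer from the isourea gives the β-hydroxy tert-butyl ester F4, and silylation with TBSOTf/2,6-lutidine then gives 23.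

Step 18. Protonation of the tetrasubstituted C4=C5 bond in strong acid may cause double-bond migration or skeletal rearrangement next to the quaternary centre, and desilylation may lag behind ester cleavage. The fallback sets out from 27 and comes back at 28 and replaces the protic acid by a silyl triflate and fluoride. TMSOTf/2,6-lutidine in CH2Cl2 at 0 °C converts the tert-butyl ester into the trimethylsilyl ester F5 without a free strong acid, and aqueous work-up gives the silyl ether acid F6. HF·pyridine in THF/pyridine then removes the silyl ether and gives 28.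

**Further compounds**

F1 | step 15 | 2-tert-butyl 7-ethyl (1S,2R,7S,7aR)-1-[(tert-butyldimethylsilyl)oxy]-4-[(1S)-1,3,3-trimethylcyclohexyl]-2,3,7,7a-tetrahydro-1H-indene-2,7-dicarboxylate | CCOC(=O)[C@H]1C=CC([C@@]2(C)CCCC(C)(C)C2)=C2C[C@@H](C(=O)OC(C)(C)C)[C@@H](O[Si](C)(C)C(C)(C)C)[C@@H]21
F2 | step 13 | (2R,3S,4E)-6-ethoxy-3-hydroxy-6-oxo-2-{3-[(1S)-1,3,3-trimethylcyclohexyl]prop-2-yn-1-yl}hex-4-eneperoxoic acid (not isolated) | CCOC(=O)/C=C/[C@H](O)[C@@H](CC#C[C@@]1(C)CCCC(C)(C)C1)C(=O)OO
F3 | step 13 | (2R,3S,4E)-6-ethoxy-3-hydroxy-6-oxo-2-{3-[(1S)-1,3,3-trimethylcyclohexyl]prop-2-yn-1-yl}hex-4-enoic acid | CCOC(=O)/C=C/[C@H](O)[C@@H](CC#C[C@@]1(C)CCCC(C)(C)C1)C(=O)O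
F4 | step 13 | 6-tert-butyl 1-ethyl (2E,4S,5R)-4-hydroxy-5-{3-[(1S)-1,3,3-trimethylcyclohexyl]prop-2-yn-1-yl}hex-2-enedioate | CCOC(=O)/C=C/[C@H](O)[C@@H](CC#C[C@@]1(C)CCCC(C)(C)C1)C(=O)OC(C)(C)C
F5 | step 18 | trimethylsilyl (1S,2R,7S,7aR)-7-[(butanoyloxy)methyl]-1-[(tert-butyldimethylsilyl)oxy]-4-[(1S)-1,3,3-trimethylcyclohexyl]-2,3,5,6,7,7a-hexahydro-1H-indene-2-carboxylate (not isolated) | CCCC(=O)OC[C@H]1CCC([C@@]2(C)CCCC(C)(C)C2)=C2C[C@@H](C(=O)O[Si](C)(C)C)[C@@H](O[Si](C)(C)C(C)(C)C)[C@@H]21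
F6 | step 18 | (1S,2R,7S,7aR)-7-[(butanoyloxy)methyl]-1-[(tert-butyldimethylsilyl)oxy]-4-[(1S)-1,3,3-trimethylcyclohexyl]-2,3,5,6,7,7a-hexahydro-1H-indene-2-carboxylic acid | CCCC(=O)OC[C@H]1CCC([C@@]2(C)CCCC(C)(C)C2)=C2C[C@@H](C(=O)O)[C@@H](O[Si](C)(C)C(C)(C)C)[C@@H]21
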